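**Retrosynthetic overview**
Target ⇐ O-demethylation ⇐ twofold Vilsmeier formylation of ring B of a 2-arylchroman whose ring A already carries its formyl group (masked as a dioxolane until the pyran ring is closed).
Pyran ring ⇐ acid-mediated O1–C2 closure of a benzylic alcohol; the C2–OH and the para oxygen of ring B both come from C–B bonds.
C3–C4 and C2–aryl bonds ⇐ one conjunctive coupling of a ring-A o-quinone methide with an (E)-alkenyl(aryl)borate, with a 1,2-aryl shift from boron to carbon (key step, sets C3 and C4).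
Pieces: 1,3-dimethoxybenzene (ring A), 3-methylbutanal (C4 and isobutyl), 3-methylbut-1-yne (C2, C3, isopropyl), 1,3-bis(methoxymethoxy)benzene (ring B).
Ring order: aromatic rings A and B are bought and oxygenated by C–H borylation; the pyran ring is the only ring built and is closed late, once C2, C3 and C4 are in place.

Assumption: the dimethyl and bis-MOM ethers of resorcinol are bought as protected resorcinol (Bpin = pinacolatoboryl, MOM = methoxymethyl, Boc2O = di-tert-butyl dicarbonate).

Step 1
Reactants: 1 1,3-dimethoxybenzene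
Product: 2 2-(2,6-dimethoxyphenyl)-1,3-dioxolane
Conditions: nBuLi, THF, 0 °C to rt; MgBr2·OEt2; 2-methoxy-1,3-dioxolane, THF–toluene, 80 °C; H2O quench
Reagents that add atoms: 2-methoxy-1,3-dioxolane, COC1OCCO1
Why: Directed ortho-metalation puts lithium only between the two methoxy groups, and after transmetalation the aryl Grignard reagent displaces methoxide from the cyclic orthoformate (Bodroux–Chichibabin acetal synthesis), so the future C6 formyl carbon enters masked and with unambiguous regiochemistry.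

Step 2
Reactants: 2 2-(2,6-dimethoxyphenyl)-1,3-dioxolane
Product: 4 4-(1,3-dioxolan-2-yl)-3,5-dimethoxyphenol, via arylboronate 3 (not isolated)
Conditions: HBpin, [Ir(OMe)(1,5-cyclooctadiene)]2 (1.5 mol %), 4,4′-di-tert-butyl-2,2′-bipyridine (3 mol %), THF, 80 °C; then Me3NO, THF, 50 °C; work-up at pH 7–8
Reagents that add atoms: trimethylamine N-oxide, C[N+](C)(C)[O-]
Why: Sterically controlled iridium-catalysed C–H borylation (Hartwig–Miyaura type) can only reach the C–H para to the acetal, and amine N-oxide oxidation of the C–B bond gives the phenol without acid or peroxide, which the electron-rich aryl acetal would not tolerate.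

Step 3
Reactants: 4 4-(1,3-dioxolan-2-yl)-3,5-dimethoxyphenol; 5 3-methylbutanal
Product: 6 4-(1,3-dioxolan-2-yl)-2-(1-hydroxy-3-methylbutyl)-3,5-dimethoxyphenol (racemic)
Conditions: EtMgBr (1.0 equiv), Et2O, 0 °C; solvent switch to toluene; 5 (1.2 equiv), rt; H2O quench
Reagents that add atoms: none
Why: The bromomagnesium phenoxide delivers the aldehyde to the ortho carbon through a six-membered chelate (Casiraghi ortho-hydroxyalkylation); the two ortho positions are equivalent, the para position is blocked, and the racemic carbinol centre is erased in step 5.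

Step 4
Reactants: 7 3-methylbut-1-yne
Product: 8 2-[(E)-3-methylbut-1-en-1-yl]-4,4,5,5-tetramethyl-1,3,2-dioxaborolane
Conditions: HBpin, Cp2Zr(H)Cl (5 mol %), Et3N (10 mol %), neat, sealed tube, 60 °C
Reagents that add atoms: pinacolborane, B1OC(C)(C)C(C)(C)O1
Why: Zirconocene-catalysed hydroboration of the terminal alkyne (hydrozirconation, then Zr-to-B exchange) is a syn addition that gives only the (E)-alkenylboronate.

Step 5
Reactants: 6 4-(1,3-dioxolan-2-yl)-2-(1-hydroxy-3-methylbutyl)-3,5-dimethoxyphenol; 8 2-[(E)-3-methylbut-1-en-1-yl]-4,4,5,5-tetramethyl-1,3,2-dioxaborolane; 9 1,3-bis(methoxymethoxy)benzene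
Product: 13 2-[(1R,2R,3S)-1-[2,6-bis(methoxymethoxy)phenyl]-5-methyl-2-(propan-2-yl)-1-(4,4,5,5-tetramethyl-1,3,2-dioxaborolan-2-yl)hexan-3-yl]-4-(1,3-dioxolan-2-yl)-3,5-dimethoxyphenol, via aryllithium 10 (not isolated), via borate 11 (not isolated), via quinone methide 12 (not isolated)
Conditions: 9, nBuLi (1.0 equiv), THF, 0 °C, then 8, −78 to 0 °C (gives 11); separately 6, nBuLi (2.0 equiv), THF–toluene 1:4, −78 °C, then Boc2O (gives 12); 11 added together with N-benzyl-9-deoxy-9-epi-9-[3-[3,5-bis(trifluoromethyl)phenyl]ureido]cinchoninium or -cinchonidinium bromide (10 mol %, the pseudoenantiomer that gives the (1R,2R,3S) product), −78 to −40 °C; AcOH quench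
Reagents that add atoms: none
Why: Proposed new method: the neutral o-quinone methide 12, hydrogen-bonded through its carbonyl oxygen to the urea of the chiral ammonium cation whose counter-ion is borate 11, is attacked at C4 by the β-carbon of the alkenylborate while the aryl group shifts 1,2 from boron to the α-carbon anti to the new C–C bond (stereospecific 1,2-metallate rearrangement), so one step forms C3–C4 and C2–aryl; the ion pair selects the quinone methide face (C4, S), an open antiperiplanar transition state with the isopropyl group gauche only to hydrogen gives the relative configuration needed for the 3,4-cis chroman (C3, R), and C2 (R, from anti migration) is not critical because step 7 re-sets it; the closest known reactions are the electrophile-induced 1,2-migrations of alkenylboronate complexes with stabilised carbocations (tropylium, iminium ions) and urea–ammonium ion-pair-catalysed additions of anionic nucleophiles to o-quinone methides, while quinone methide release by Boc transfer and elimination is known.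

Step 6
Reactants: 13 2-[(1R,2R,3S)-1-[2,6-bis(methoxymethoxy)phenyl]-5-methyl-2-(propan-2-yl)-1-(4,4,5,5-tetramethyl-1,3,2-dioxaborolan-2-yl)hexan-3-yl]-4-(1,3-dioxolan-2-yl)-3,5-dimethoxyphenol
Product: 15 4-(1,3-dioxolan-2-yl)-2-[(1R,2R,3S)-1-hydroxy-1-[4-hydroxy-2,6-bis(methoxymethoxy)phenyl]-5-methyl-2-(propan-2-yl)hexan-3-yl]-3,5-dimethoxyphenol, via trisboronate 14 (not isolated)
Conditions: HBpin (3 equiv), [Ir(OMe)(1,5-cyclooctadiene)]2 (2 mol %), 4,4′-di-tert-butyl-2,2′-bipyridine (4 mol %), THF, 70 °C; then Me3NO, THF, 60 °C; aqueous work-up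
Reagents that add atoms: trimethylamine N-oxide, C[N+](C)(C)[O-]
Why: HBpin first masks the phenol as its O-Bpin ester, sterically controlled iridium-catalysed C–H borylation then hits the only unhindered aryl C–H (para position of ring B), and N-oxide oxidation turns both C–B bonds into C–O bonds with retention (boronate oxidation) while the O–B bond is hydrolysed on work-up.

Step 7
Reactants: 15 4-(1,3-dioxolan-2-yl)-2-[(1R,2R,3S)-1-hydroxy-1-[4-hydroxy-2,6-bis(methoxymethoxy)phenyl]-5-methyl-2-(propan-2-yl)hexan-3-yl]-3,5-dimethoxyphenol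
Product: 16 (2R,3R,4S)-5,7-dimethoxy-4-(2-methylpropyl)-3-(propan-2-yl)-2-(2,4,6-trihydroxyphenyl)-3,4-dihydro-2H-chromene-6-carbaldehyde
Conditions: 2 M aq HCl, THF–MeOH, 0.02 M, 40 °C
Reagents that add atoms: water, O
Why: The benzylic alcohol ionises to a cation stabilised by trioxygenated ring B and is trapped by the ring-A phenol, the only free oxygen ortho to the side chain (SN1 cycloetherification), under thermodynamic control that puts the C2 aryl group equatorial and trans to the C3 isopropyl group (2R), while the same acid cleaves both MOM ethers and the dioxolane.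

Step 8
Reactants: 16 (2R,3R,4S)-5,7-dimethoxy-4-(2-methylpropyl)-3-(propan-2-yl)-2-(2,4,6-trihydroxyphenyl)-3,4-dihydro-2H-chromene-6-carbaldehyde
Product: 17 5-[(2R,3R,4S)-6-formyl-5,7-dimethoxy-4-(2-methylpropyl)-3-(propan-2-yl)-3,4-dihydro-2H-chromen-2-yl]-2,4,6-trihydroxybenzene-1,3-dicarbaldehyde
Conditions: POCl3 (4 equiv), DMF (6 equiv), EtOAc, 0 °C to rt; then H2O, 50 °C
Reagents that add atoms: N,N-dimethylformamide, CN(C)C=O; water, O
Why: Vilsmeier–Haack formylation takes place twice on the free phloroglucinol ring B at its two open positions, whereas ring A, a non-phenolic aryl ether already deactivated by its formyl group, is left alone at C8.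

Step 9
Reactants: 17 5-[(2R,3R,4S)-6-formyl-5,7-dimethoxy-4-(2-methylpropyl)-3-(propan-2-yl)-3,4-dihydro-2H-chromen-2-yl]-2,4,6-trihydroxybenzene-1,3-dicarbaldehyde
Product: 18 5-[(2R,3R,4S)-6-formyl-5,7-dihydroxy-4-(2-methylpropyl)-3-(propan-2-yl)-3,4-dihydro-2H-chromen-2-yl]-2,4,6-trihydroxybenzene-1,3-dicarbaldehyde
Conditions: BBr3 (6 equiv), CH2Cl2, −78 to 0 °C; then H2O
Reagents that add atoms: none
Why: BBr3 cleaves the two aryl methyl ethers, each ortho to the ring-A formyl group (chelation-assisted Lewis-acid ether cleavage), and the diformylated ring B no longer stabilises a C2 cation, so the chroman and its three stereocentres survive.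

**Compound list**
1 | 1,3-dimethoxybenzene | COc1cccc(OC)c1 | starting material
2 | 2-(2,6-dimethoxyphenyl)-1,3-dioxolane | COc1cccc(OC)c1C1OCCO1 | intermediate
3 | 2-[4-(1,3-dioxolan-2-yl)-3,5-dimethoxyphenyl]-4,4,5,5-tetramethyl-1,3,2-dioxaborolane | COc1cc(B2OC(C)(C)C(C)(C)O2)cc(OC)c1C1OCCO1 | intermediate (not isolated)
4 | 4-(1,3-dioxolan-2-yl)-3,5-dimethoxyphenol | COc1cc(O)cc(OC)c1C1OCCO1 | intermediate
5 | 3-methylbutanal | CC(C)CC=O | starting material
6 | 4-(1,3-dioxolan-2-yl)-2-(1-hydroxy-3-methylbutyl)-3,5-dimethoxyphenol (racemic) | COc1cc(O)c(C(O)CC(C)C)c(OC)c1C1OCCO1 | intermediate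
7 | 3-methylbut-1-yne | CC(C)C#C | starting material
8 | 2-[(E)-3-methylbut-1-en-1-yl]-4,4,5,5-tetramethyl-1,3,2-dioxaborolane | CC(C)/C=C/B1OC(C)(C)C(C)(C)O1 | intermediate
9 | 1,3-bis(methoxymethoxy)benzene | COCOc1cccc(OCOC)c1 | starting material
10 | [2,6-bis(methoxymethoxy)phenyl]lithium | [Li]c1c(OCOC)cccc1OCOC | intermediate (not isolated)
11 | lithium [2,6-bis(methoxymethoxy)phenyl][(E)-3-methylbut-1-en-1-yl](pinacolato)borate | [Li+].CC(C)/C=C/[B-]1(c2c(OCOC)cccc2OCOC)OC(C)(C)C(C)(C)O1 | intermediate (not isolated)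
12 | 4-(1,3-dioxolan-2-yl)-3,5-dimethoxy-6-(3-methylbutylidene)cyclohexa-2,4-dien-1-one | O=C1C=C(OC)C(C2OCCO2)=C(OC)C1=CCC(C)C | intermediate (not isolated)
13 | 2-[(1R,2R,3S)-1-[2,6-bis(methoxymethoxy)phenyl]-5-methyl-2-(propan-2-yl)-1-(4,4,5,5-tetramethyl-1,3,2-dioxaborolan-2-yl)hexan-3-yl]-4-(1,3-dioxolan-2-yl)-3,5-dimethoxyphenol | CC(C)C[C@@H]([C@@H](C(C)C)[C@@H](B1OC(C)(C)C(C)(C)O1)c1c(OCOC)cccc1OCOC)c1c(O)cc(OC)c(C2OCCO2)c1OC | intermediate
14 | 2-[2-[(1R,2R,3S)-1-[2,6-bis(methoxymethoxy)-4-(4,4,5,5-tetramethyl-1,3,2-dioxaborolan-2-yl)phenyl]-5-methyl-2-(propan-2-yl)-1-(4,4,5,5-tetramethyl-1,3,2-dioxaborolan-2-yl)hexan-3-yl]-4-(1,3-dioxolan-2-yl)-3,5-dimethoxyphenoxy]-4,4,5,5-tetramethyl-1,3,2-dioxaborolane | CC(C)C[C@@H]([C@@H](C(C)C)[C@@H](B1OC(C)(C)C(C)(C)O1)c1c(OCOC)cc(B2OC(C)(C)C(C)(C)O2)cc1OCOC)c1c(OB2OC(C)(C)C(C)(C)O2)cc(OC)c(C2OCCO2)c1OC | intermediate (not isolated)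
15 | 4-(1,3-dioxolan-2-yl)-2-[(1R,2R,3S)-1-hydroxy-1-[4-hydroxy-2,6-bis(methoxymethoxy)phenyl]-5-methyl-2-(propan-2-yl)hexan-3-yl]-3,5-dimethoxyphenol | CC(C)C[C@@H]([C@@H](C(C)C)[C@@H](O)c1c(OCOC)cc(O)cc1OCOC)c1c(O)cc(OC)c(C2OCCO2)c1OC | intermediate
16 | (2R,3R,4S)-5,7-dimethoxy-4-(2-methylpropyl)-3-(propan-2-yl)-2-(2,4,6-trihydroxyphenyl)-3,4-dihydro-2H-chromene-6-carbaldehyde | CC(C)C[C@@H]1c2c(cc(OC)c(C=O)c2OC)O[C@@H](c2c(O)cc(O)cc2O)[C@@H]1C(C)C | intermediate
17 | 5-[(2R,3R,4S)-6-formyl-5,7-dimethoxy-4-(2-methylpropyl)-3-(propan-2-yl)-3,4-dihydro-2H-chromen-2-yl]-2,4,6-trihydroxybenzene-1,3-dicarbaldehyde | CC(C)C[C@@H]1c2c(cc(OC)c(C=O)c2OC)O[C@@H](c2c(O)c(C=O)c(O)c(C=O)c2O)[C@@H]1C(C)C | intermediate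
18 | 5-[(2R,3R,4S)-6-formyl-5,7-dihydroxy-4-(2-methylpropyl)-3-(propan-2-yl)-3,4-dihydro-2H-chromen-2-yl]-2,4,6-trihydroxybenzene-1,3-dicarbaldehyde | CC(C)C[C@@H]1c2c(cc(O)c(C=O)c2O)O[C@@H](c2c(O)c(C=O)c(O)c(C=O)c2O)[C@@H]1C(C)C | target

**Step count and risks**
Total steps: 9. Longest linear sequence: 8 (steps 1, 2, 3, 5, 6, 7, 8, 9).

Steps most likely to fail:

Step 5, the proposed conjunctive coupling. The risks are a racemic background reaction of the lithium borate, an E/Z mixture of 12 that erodes face selection, low simple diastereoselection, and 1,5-hydrogen shift of 12 to the styrene. The catalyst antipode (cinchonine- or cinchonidine-derived) has to be chosen by a first screen.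

Step 7, the global acid step. The risks are intermolecular condensation between the freed phloroglucinol ring and the freed aldehyde, and slow epimerisation at C3 through reversible loss of a proton from the C2 cation. The fallback sets out from 15 and comes back at 16. Pyridinium p-toluenesulfonate in wet acetone at rt closes the pyran ring and exchanges the dioxolane while the MOM ethers stay, giving (2R,3R,4S)-2-[4-hydroxy-2,6-bis(methoxymethoxy)phenyl]-5,7-dimethoxy-4-(2-methylpropyl)-3-(propan-2-yl)-3,4-dihydro-2H-chromene-6-carbaldehyde F1. The MOM groups are then removed under aprotic conditions with bromotrimethylsilane in CH2Cl2 at −30 °C to give 16.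

Step 3, the ortho-hydroxyalkylation. The risks are over-reaction of the very electron-rich product through its quinone methide to a bis(aryl)alkane, and aldol chemistry of the enolisable aldehyde. The fallback sets out from 4 and comes back at 6. Ortho-formylation of 4 with MgCl2, Et3N and paraformaldehyde in MeCN gives 5-(1,3-dioxolan-2-yl)-2-hydroxy-4,6-dimethoxybenzaldehyde F2, and isobutylmagnesium bromide (2.2 equiv, THF, −78 °C) adds to the aldehyde to give 6.

**Further compounds**
F1 | step 7 | (2R,3R,4S)-2-[4-hydroxy-2,6-bis(methoxymethoxy)phenyl]-5,7-dimethoxy-4-(2-methylpropyl)-3-(propan-2-yl)-3,4-dihydro-2H-chromene-6-carbaldehyde | CC(C)C[C@@H]1c2c(cc(OC)c(C=O)c2OC)O[C@@H](c2c(OCOC)cc(O)cc2OCOC)[C@@H]1C(C)C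
F2 | step 3 | 5-(1,3-dioxolan-2-yl)-2-hydroxy-4,6-dimethoxybenzaldehyde | COc1cc(O)c(C=O)c(OC)c1C1OCCO1
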